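At 2.50 h the ash readings stand at 2.1% of substrate and 5.5% of target, so 5.62% of the substrate that has reacted reads as target.

| flask | substrate | temperature | remark | time |
|---|---|---|---|---|
| ash | 0.35 M | 0 °C | run made earlier |  |
| amber | 0.50 M | 20 °C |  | 12 h |
| violet | 0.10 M | 40 °C |  | 12 h |
| green | 0.32 M | 0 °C |  | 12 h |
| teal | 0.15 M | −30 °C |  | 12 h |
| blue | 0.32 M | 15 °C |  | 12 h |

ash run (percent of the substrate charged)

| time / h | target / % | substrate / % |
|---|---|---|
| 0.133 | 0 | 87.0 |
| 0.333 | 0 | 70.5 |
| 0.667 | 0 | 46.7 |
| 1.00 | 0.6 | 30.2 |
| 1.33 | 1.8 | 17.6 |
| 2.00 | 3.4 | 5.3 |
| 2.50 | 5.5 | 2.1 |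

(scatter of a reading: 0.3 percentage points)

- the earlier runs do not show what temperature does; that part of a forecast is a guess

- all flasks from highest to lowest amount of target, in percent of the substrate charged, at 12 h (amber / violet / green / teal / blue)
- the amount of target, in percent of the substrate charged of the flask you put first, at 12 h
- the amount of target, in percent of the substrate charged of the flask you put last, at 12 h

The rule of thumb I use at the bench is first-order decay: substrate falls as exp(−k t) with one constant k. The first ash reading gives k = 1.05 /h, so ln(2)/k is 0.662 h. This substrate half-life is the quantity I carry. Green stands at the same temperature with a slightly smaller charge, and its 12 h spans 18.1 half-lives, so I reckon <0.001% of its substrate remaining.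

The rule has a border, and a ratio finds it. The ash reading at 2.00 h gives a constant of 1.47 /h, which is 1.40 times the first, with a scatter of 0.3 percentage points on a reading of 5.3%. Late in the ash run, then, the substrate readings fall faster than the half-life says. The rule also tells when substrate leaves, not what it becomes, so my reckoning gives no figure for target.

The target figures are the forecast's own: violet > amber > blue > green > teal, with 90% at the top and 0.2% at the bottom. One of its grounds reads: “Target appears only after a lag, while substrate is already half gone”.

The flasks give violet > blue > amber > green > teal, and teal stands at 0% of target at 12 h.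

    substrate → intermediate A (k = 0.0170 /min, Ea = 87.0 kJ/mol)
    intermediate A → intermediate B (k = 0.0194 /min, Ea = 75.0 kJ/mol)
    intermediate B → intermediate C (k = 0.00567 /min, Ea = 84.0 kJ/mol)
    intermediate C → target (k = 0.00992 /min, Ea = 94.0 kJ/mol)
    substrate + intermediate B → side product (k = 0.121 /M/min, Ea = 49.0 kJ/mol)
    target ⇌ isomer of the product (K = 0.317, k = 8.05 × 10⁻⁴ /min, Ea = 93.0 kJ/mol, ΔH = 7.00 kJ/mol)
    (constants at 0 °C)

Violet gives 66.5% of target against the forecast's 90%, and beside it stand 31.2% of isomer of the product at a conversion of 100%. Green holds 0.00945% of substrate at 6.00 h, where the ash half-life gives 0.187%. Teal keeps 89% of its substrate at 12 h, which, read as first-order decay, is a half-life of 74.7 h, or 113 times the ash value. Carried forward to 120 h, that teal half-life gives 32.8% of substrate, and the teal flask then holds 17.7%.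

The earlier runs and the new flask come from a simulation with made-up constants; noise was put on by code.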